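**Plan**

Labels: ring C is the central benzene. C-1 and C-5 bear the two identical arms through oxygen, C-3 the hydroxyl, C-6 the third ether oxygen. Each arm is a biaryl of an inner ring (B or D, bonded to the ether oxygen) and an outer phloroglucinol ring (A or E). Ring F is the 3,4,5-trihydroxyphenyl group, with F-1 on the C-6 oxygen.
Enabling feature: ring F has oxygen at F-3, F-4 and F-5, hydrogen at F-2 and F-6, and a mirror axis through F-1 and F-4, and its ether oxygen on C-6 is walled in by the aryloxy groups at C-1 and C-5. F-3/F-4/F-5 is therefore 1,3-dimethoxyacetone, and F-2/F-1/F-6 is a 2-oxymalonaldehyde unit that can be grown on the C-6 oxygen, so no aryl group has to be forced onto it.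
Cuts, in retrosynthetic order: the fifteen O–CH3 bonds; F-2–F-3 and F-5–F-6 (ring F opened); F-1–F-2 (aminomethylene carbon); O–F-1 (two-carbon unit F-1/F-6); C-6–O traced back to C-6–CHO; the aryl ether bonds at C-1 and C-5; the arm hydroxyl traced back to a formyl group; the A–B (= E–D) biaryl bond.
Forward order: rings A to E are bought as benzenes. The A–B biaryl is joined first and two copies are hung on ring C in one double SNAr. The formyl activator then becomes the C-6 oxygen and a three-carbon handle is built on it. Ring F, the only ring made, closes last before global demethylation.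
Stereochemistry: none has to be set. The target has no stereocentre and no stereogenic axis, because rings A and E are symmetric about their biaryl bonds, and the Z double bond of the enaminal vanishes into ring F.

Key step: step 9

Remark: ArO stands for the (2,2',4,4',6,6'-hexamethoxybiphenyl-3-yl)oxy group, the permethylated arm. Hyphenated labels such as F-1 are ring atoms, and unhyphenated F1 to F4 are compounds of the fallbacks. All six starting materials are taken to be catalogue compounds.

**Route**

Step 1
Reactants: 1 2,4,6-trimethoxybenzaldehyde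
Product: 2 3-bromo-2,4,6-trimethoxybenzaldehyde
Conditions: NBS (1.0 equiv), MeCN, 0 °C to rt, dark
Reagents that add atoms: N-bromosuccinimide, O=C1CCC(=O)N1Br
Why: Electrophilic aromatic bromination: C3 lies ortho, ortho and para to the three methoxy groups, and the formyl group together with the first bromine slows a second substitution, so one equivalent of NBS should stop at the monobromide.

Step 2
Reactants: 2 3-bromo-2,4,6-trimethoxybenzaldehyde; 3 2,4,6-trimethoxyphenylboronic acid
Product: 4 2,2',4,4',6,6'-hexamethoxybiphenyl-3-carbaldehyde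
Conditions: 3 (1.8 equiv), Pd(OAc)2 (5 mol %), SPhos (10 mol %), K3PO4 (3 equiv), toluene/H2O 10:1, 90 °C, Ar
Reagents that add atoms: none
Why: Suzuki–Miyaura coupling: zerovalent palladium carrying the bulky, electron-rich biarylphosphine is the established system for tetra-ortho-substituted biaryls, the formyl group eases oxidative addition into the C–Br bond, and the surplus of 3 covers its protodeboronation.

Step 3
Reactants: 4 2,2',4,4',6,6'-hexamethoxybiphenyl-3-carbaldehyde
Product: 6 2,2',4,4',6,6'-hexamethoxybiphenyl-3-ol (ArOH), via aryl formate 5 (not isolated)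
Conditions: mCPBA (1.2 equiv), CH2Cl2, 0 °C to rt; wash with aq Na2SO3/NaHCO3; then K2CO3 (0.2 equiv), MeOH, rt, Ar
Reagents that add atoms: 3-chloroperoxybenzoic acid, OOC(=O)c1cccc(Cl)c1
Why: Baeyer–Villiger oxidation with a Dakin-type overall outcome: in the peracid adduct the trialkoxyaryl group migrates in preference to hydrogen, and the labile formate is removed by mild methanolysis that leaves every methyl ether untouched.

Step 4
Reactants: 6 2,2',4,4',6,6'-hexamethoxybiphenyl-3-ol (2.2 equiv); 7 2,6-difluoro-4-methoxybenzaldehyde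
Product: 9 2,6-bis(ArO)-4-methoxybenzaldehyde, via monofluoro aldehyde 8 (not isolated)
Conditions: Cs2CO3 (3 equiv), DMSO, 110 °C, Ar
Reagents that add atoms: none
Why: Double nucleophilic aromatic substitution (SNAr): both fluorines (at C-1 and C-5) are ortho to the formyl group on C-6, which stabilises the Meisenheimer adducts, while the C-3 methoxy group is meta to both reacting carbons and feeds no charge into them, so the cesium phenoxide of 6 should displace the two fluorides one after the other.

Step 5
Reactants: 9 2,6-bis(ArO)-4-methoxybenzaldehyde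
Product: 11 2,6-bis(ArO)-4-methoxyphenol, via aryl formate 10 (not isolated)
Conditions: mCPBA (1.2 equiv), CH2Cl2, 0 °C to rt; wash with aq Na2SO3/NaHCO3; then K2CO3 (0.2 equiv), MeOH, rt, Ar
Reagents that add atoms: 3-chloroperoxybenzoic acid, OOC(=O)c1cccc(Cl)c1
Why: Baeyer–Villiger oxidation: the small formyl group remains open to the peracid between the two arms, ring C with its two ortho and one para oxygen donors migrates readily, and the carbon that activated the SNAr is thereby exchanged for the C-6 oxygen with no site selectivity to solve.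

Step 6
Reactants: 11 2,6-bis(ArO)-4-methoxyphenol; 12 allyl bromide
Product: 13 2-(allyloxy)-1,3-bis(ArO)-5-methoxybenzene
Conditions: 12 (1.5 equiv), K2CO3 (2 equiv), DMF, 50 °C, Ar
Reagents that add atoms: none
Why: Williamson ether synthesis: SN2 attack on a slim and highly reactive allylic bromide is about the least demanding reaction the shielded C-6 phenoxide can be asked to perform, and Claisen rearrangement is excluded by the mild temperature and the two blocked ortho positions.

Step 7
Reactants: 13 2-(allyloxy)-1,3-bis(ArO)-5-methoxybenzene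
Product: 15 2-[2,6-bis(ArO)-4-methoxyphenoxy]acetaldehyde, via racemic diol 14 (not isolated)
Conditions: OsO4 (2 mol %), NaIO4 (4 equiv), 2,6-lutidine (2 equiv), 1,4-dioxane/H2O 3:1, rt
Reagents that add atoms: osmium tetroxide, O=[Os](=O)(=O)=O (delivers the oxygen, catalytic); sodium periodate, [Na+].[O-]I(=O)(=O)=O (terminal oxygen source)
Why: Lemieux–Johnson oxidation: OsO4 dihydroxylates the only alkene and periodate cleaves the diol in the same flask, and the buffered neutral medium avoids the acid that would let the new aldehyde alkylate the phloroglucinol-type rings in a Friedel–Crafts sense.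

Step 8
Reactants: 15 2-[2,6-bis(ArO)-4-methoxyphenoxy]acetaldehyde; 16 N,N-dimethylformamide dimethyl acetal
Product: 17 (Z)-2-[2,6-bis(ArO)-4-methoxyphenoxy]-3-(dimethylamino)prop-2-enal
Conditions: 15 dried azeotropically with toluene; 16 (5 equiv), toluene, 80 °C, Ar
Reagents that add atoms: none
Why: Aminomethylenation of an enolisable aldehyde with an amide acetal: methoxide released from 16 deprotonates the OCH2 group activated by the formyl and aryloxy groups, the enolate adds to the formamidinium ion, and loss of methanol gives the push–pull enaminal in its more stable Z form with the formyl group trans to NMe2.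

Step 9
Reactants: 17 (Z)-2-[2,6-bis(ArO)-4-methoxyphenoxy]-3-(dimethylamino)prop-2-enal; 18 1,3-dimethoxyacetone
Product: 20 4-[2,6-bis(ArO)-4-methoxyphenoxy]-2,6-dimethoxyphenol, via keto-enal 19 (not isolated)
Conditions: 18 (5 equiv), KOtBu (3 equiv), THF/t-BuOH 4:1, 0 °C to 60 °C, Ar; then AcOH
Reagents that add atoms: none
Why: The potassium enolate of 18 attacks the aminomethylene carbon (future F-2) of the push–pull enaminal 17 and dimethylamine leaves, an addition–elimination that forges F-2–F-3 and gives keto-enal 19 as its delocalised dienolate, in which rotation about F-1–F-2 brings the formyl group within reach. The second alpha carbon of the ketone (F-5) then adds to the formyl carbon (F-6) in a 6-(enolendo)-exo-trig aldol closure, and loss of water followed by keto–enol tautomerisation delivers the aromatic 4-aryloxy-2,6-dimethoxyphenoxide, an irreversible sink that drains the reversible aldol and Michael adducts. The closest known reaction type is the [3+3] phenol annulation of ketones with 2-substituted 3-aminoacroleins, vinamidinium salts or sodium nitromalonaldehyde; should the enolate add to the formyl group first, the resulting aminodienone closes at its other terminus to the same phenol. No stereocentre is formed, since the transient ones are erased on aromatisation. The step needs both new bonds to come from one ketone molecule and needs no regiocontrol, because 18 and the three-carbon unit of 17 are each symmetric about the F-1/F-4 axis once nitrogen and oxygen have left, and the six-membered closure is intramolecular whereas a second ketone would have to add intermolecularly. The C-6 oxygen is a mere spectator, ring F grows outward from the arms at C-1 and C-5, and aryl methyl ethers and diaryl ethers are inert to tert-butoxide at this temperature.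

Step 10
Reactants: 20 4-[2,6-bis(ArO)-4-methoxyphenoxy]-2,6-dimethoxyphenol
Product: 21 3,5-bis[(2,2',4,4',6,6'-hexahydroxybiphenyl-3-yl)oxy]-4-(3,4,5-trihydroxyphenoxy)phenol (CNP0279880.0)
Conditions: BBr3 (40 equiv), CH2Cl2, −78 °C to rt; then H2O, 0 °C; reversed-phase chromatography under Ar
Reagents that add atoms: none
Why: Lewis acid mediated cleavage of aryl methyl ethers: BBr3 binds each methoxy oxygen and bromide removes the methyl group by SN2, whereas the sp2 C–O bonds of the three diaryl ethers and the two biaryl bonds are not attacked, and hydrolysis of the aryl borates releases all sixteen hydroxyl groups.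

**Compound list**

1 | 2,4,6-trimethoxybenzaldehyde | COc1cc(OC)c(C=O)c(OC)c1 | starting material
2 | 3-bromo-2,4,6-trimethoxybenzaldehyde | COc1cc(OC)c(Br)c(OC)c1C=O | intermediate
3 | 2,4,6-trimethoxyphenylboronic acid | COc1cc(OC)c(B(O)O)c(OC)c1 | starting material
4 | 2,2',4,4',6,6'-hexamethoxybiphenyl-3-carbaldehyde | COc1cc(OC)c(-c2c(OC)cc(OC)c(C=O)c2OC)c(OC)c1 | intermediate
5 | 2,2',4,4',6,6'-hexamethoxybiphenyl-3-yl formate | COc1cc(OC)c(-c2c(OC)cc(OC)c(OC=O)c2OC)c(OC)c1 | intermediate
6 | 2,2',4,4',6,6'-hexamethoxybiphenyl-3-ol (ArOH) | COc1cc(OC)c(-c2c(OC)cc(OC)c(O)c2OC)c(OC)c1 | intermediate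
7 | 2,6-difluoro-4-methoxybenzaldehyde | COc1cc(F)c(C=O)c(F)c1 | starting material
8 | 2-(ArO)-6-fluoro-4-methoxybenzaldehyde | COc1cc(F)c(C=O)c(Oc2c(OC)cc(OC)c(-c3c(OC)cc(OC)cc3OC)c2OC)c1 | intermediate
9 | 2,6-bis(ArO)-4-methoxybenzaldehyde | COc1cc(Oc2c(OC)cc(OC)c(-c3c(OC)cc(OC)cc3OC)c2OC)c(C=O)c(Oc2c(OC)cc(OC)c(-c3c(OC)cc(OC)cc3OC)c2OC)c1 | intermediate
10 | 2,6-bis(ArO)-4-methoxyphenyl formate | COc1cc(Oc2c(OC)cc(OC)c(-c3c(OC)cc(OC)cc3OC)c2OC)c(OC=O)c(Oc2c(OC)cc(OC)c(-c3c(OC)cc(OC)cc3OC)c2OC)c1 | intermediate
11 | 2,6-bis(ArO)-4-methoxyphenol | COc1cc(Oc2c(OC)cc(OC)c(-c3c(OC)cc(OC)cc3OC)c2OC)c(O)c(Oc2c(OC)cc(OC)c(-c3c(OC)cc(OC)cc3OC)c2OC)c1 | intermediate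
12 | allyl bromide | C=CCBr | starting material
13 | 2-(allyloxy)-1,3-bis(ArO)-5-methoxybenzene | COc1cc(Oc2c(OC)cc(OC)c(-c3c(OC)cc(OC)cc3OC)c2OC)c(OCC=C)c(Oc2c(OC)cc(OC)c(-c3c(OC)cc(OC)cc3OC)c2OC)c1 | intermediate
14 | 3-[2,6-bis(ArO)-4-methoxyphenoxy]propane-1,2-diol (racemic) | COc1cc(Oc2c(OC)cc(OC)c(-c3c(OC)cc(OC)cc3OC)c2OC)c(OCC(O)CO)c(Oc2c(OC)cc(OC)c(-c3c(OC)cc(OC)cc3OC)c2OC)c1 | intermediate
15 | 2-[2,6-bis(ArO)-4-methoxyphenoxy]acetaldehyde | COc1cc(Oc2c(OC)cc(OC)c(-c3c(OC)cc(OC)cc3OC)c2OC)c(OCC=O)c(Oc2c(OC)cc(OC)c(-c3c(OC)cc(OC)cc3OC)c2OC)c1 | intermediate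
16 | N,N-dimethylformamide dimethyl acetal | COC(OC)N(C)C | starting material
17 | (Z)-2-[2,6-bis(ArO)-4-methoxyphenoxy]-3-(dimethylamino)prop-2-enal | COc1cc(Oc2c(OC)cc(OC)c(-c3c(OC)cc(OC)cc3OC)c2OC)c(O/C(C=O)=C\N(C)C)c(Oc2c(OC)cc(OC)c(-c3c(OC)cc(OC)cc3OC)c2OC)c1 | intermediate
18 | 1,3-dimethoxyacetone | COCC(=O)COC | starting material
19 | 2-[2,6-bis(ArO)-4-methoxyphenoxy]-4,6-dimethoxy-5-oxohex-2-enal (present as its potassium dienolate; double-bond geometry and C4 configuration labile) | COc1cc(Oc2c(OC)cc(OC)c(-c3c(OC)cc(OC)cc3OC)c2OC)c(OC(C=O)=CC(OC)C(=O)COC)c(Oc2c(OC)cc(OC)c(-c3c(OC)cc(OC)cc3OC)c2OC)c1 | intermediate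
20 | 4-[2,6-bis(ArO)-4-methoxyphenoxy]-2,6-dimethoxyphenol | COc1cc(Oc2c(OC)cc(OC)c(-c3c(OC)cc(OC)cc3OC)c2OC)c(Oc2cc(OC)c(O)c(OC)c2)c(Oc2c(OC)cc(OC)c(-c3c(OC)cc(OC)cc3OC)c2OC)c1 | intermediate
21 | 3,5-bis[(2,2',4,4',6,6'-hexahydroxybiphenyl-3-yl)oxy]-4-(3,4,5-trihydroxyphenoxy)phenol (CNP0279880.0) | Oc1cc(O)c(-c2c(O)cc(O)c(Oc3cc(O)cc(Oc4c(O)cc(O)c(-c5c(O)cc(O)cc5O)c4O)c3Oc3cc(O)c(O)c(O)c3)c2O)c(O)c1 | target

**Step count and risks**

Total step count: 10. Longest linear sequence: 10 steps (1 to 21).

Steps most likely to fail:

Step 9. The enaminal is a vinylogous formamide and only a modest electrophile. Enolate addition may therefore lag behind self-condensation of the ketone, or behind hydrolysis of the enaminal by the water the reaction itself releases. The open-chain adduct may also rest as its stabilised dienolate without closing. The fallback sets out from 11 and comes back to the route at 21. Ring F is brought in ready-made by a copper-catalysed Ullmann-type O-arylation of phenol 11 with commercial 5-iodo-1,2,3-trimethoxybenzene (CuI, picolinic acid, K3PO4, DMSO, 100 °C). This catalyst system was developed for di-ortho-substituted phenols and is helped here by an iodide without ortho substituents. It should give 1,3-bis(ArO)-5-methoxy-2-(3,4,5-trimethoxyphenoxy)benzene F1, whose sixteen methyl ethers are cleaved with BBr3 as in step 10 to give 21.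

Step 4. The second displacement may stall, because the remaining fluorine sits next to a formyl group that the first arm pushes out of conjugation. Prolonged heating also invites demethylation of methoxy groups by the phenoxide and oxidative loss of the electron-rich phenoxide. The fallback sets out from 6 and comes back to the route at 11, so steps 4 and 5 are bypassed. Commercial 2,6-dibromo-4-methoxyphenol is benzylated (BnBr, K2CO3, DMF) to 2-(benzyloxy)-1,3-dibromo-5-methoxybenzene F2. A double Ullmann ether coupling with 6 (2.4 equiv, CuI, picolinic acid, K3PO4, DMSO, 110 °C) should give 2-(benzyloxy)-1,3-bis(ArO)-5-methoxybenzene F3. Hydrogenolysis (H2, Pd/C, EtOAc/MeOH) then frees the C-6 hydroxyl of 11.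

Step 10. Partly cleaved boron aryloxides may precipitate and stop the reaction short of fifteen cleavages. The free polyphenol may also be lost to air oxidation and irreversible adsorption during isolation. The fallback sets out from 20 and comes back to the route at 21. The crude product of the BBr3 treatment is not purified but peracetylated at once (Ac2O, pyridine, rt) to the hexadecaacetate of the target F4. This compound can be chromatographed on silica and separated from under-cleaved material. Acid-catalysed methanolysis (catalytic HCl, MeOH, Ar) followed by evaporation then releases 21 without a chromatographic step on the free phenol.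

**Further compounds**

F1 | step 9 | 1,3-bis(ArO)-5-methoxy-2-(3,4,5-trimethoxyphenoxy)benzene | COc1cc(Oc2c(OC)cc(OC)c(-c3c(OC)cc(OC)cc3OC)c2OC)c(Oc2cc(OC)c(OC)c(OC)c2)c(Oc2c(OC)cc(OC)c(-c3c(OC)cc(OC)cc3OC)c2OC)c1
F2 | step 4 | 2-(benzyloxy)-1,3-dibromo-5-methoxybenzene | COc1cc(Br)c(OCc2ccccc2)c(Br)c1
F3 | step 4 | 2-(benzyloxy)-1,3-bis(ArO)-5-methoxybenzene | COc1cc(Oc2c(OC)cc(OC)c(-c3c(OC)cc(OC)cc3OC)c2OC)c(OCc2ccccc2)c(Oc2c(OC)cc(OC)c(-c3c(OC)cc(OC)cc3OC)c2OC)c1
F4 | step 10 | hexadecaacetate of the target | CC(=O)Oc1cc(OC(C)=O)c(-c2c(OC(C)=O)cc(OC(C)=O)c(Oc3cc(OC(C)=O)cc(Oc4c(OC(C)=O)cc(OC(C)=O)c(-c5c(OC(C)=O)cc(OC(C)=O)cc5OC(C)=O)c4OC(C)=O)c3Oc3cc(OC(C)=O)c(OC(C)=O)c(OC(C)=O)c3)c2OC(C)=O)c(OC(C)=O)c1
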